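**Retrosynthetic overview**
- The C50 diol comes from reduction of its side-chain ethyl ester, which is cut at C7=C8 (Julia–Kocienski) into a ring C15 tetrazolyl sulfone and a C35 polyenal.
- The C35 polyenal comes from a mono-Wittig reaction (C7'=C8') of the commercial C20 dialdehyde with an acyclic C15 phosphonium salt; its C2' centre is set by anti-prenylation of a chiral-pool hydroxy diester, whose carbinol is then excised by glycol cleavage.
- The ring sulfone comes from a homoallylic alcohol made in the key [2,3]-sigmatropic Wittig–Still shift (C4–O to C6–C7, alkene to C4=C5), which transfers chirality to C6, trans to the C2 arm.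
- The allylic alcohol comes from Wharton transposition of a trans-epoxy ketone, from a 2-methylcyclohexenone, from ozonolysis/aldol ring expansion of a pinene-derived chiral-pool cyclopentene aldehyde that carries C2.
- Ring order: the single carbocycle (the cyclohexene) is formed first, in the ozonolysis/aldol step; no other ring is made.

Assumption: the target is taken exactly as the SMILES reads, i.e. ring C6 (R) and C2 (S) with the C2 side chain trans to the C6 polyene chain, C2' (R), all chain double bonds E.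

**Step 1**
Reactants: 1 (S)-α-campholenic aldehyde, 2-[(1S)-2,2,3-trimethylcyclopent-3-en-1-yl]acetaldehyde
Product: 2 (4S)-4-(2,2-dimethoxyethyl)-1,5,5-trimethylcyclopent-1-ene
Conditions: HC(OMe)3, p-TsOH·H2O (cat.), MeOH, rt
Reagents that add atoms: trimethyl orthoformate COC(OC)OC
Why: Acid-catalysed acetalisation masks the aldehyde arm so that the two CH2 arms on the bought stereocentre stay different once the ring is cleaved, and the stereocentre itself is not touched.

**Step 2**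
Reactants: 2 (4S)-4-(2,2-dimethoxyethyl)-1,5,5-trimethylcyclopent-1-ene
Product: 4 (5S)-5-(2,2-dimethoxyethyl)-6,6-dimethylcyclohex-2-en-1-one, via keto-aldehyde 3 (not isolated)
Conditions: O3, CH2Cl2, −78 °C; Me2S, −78 °C → rt; solvent switch; KOH (0.3 equiv), MeOH, 0 → 40 °C
Reagents that add atoms: ozone [O-][O+]=O
Why: Ozonolysis of the only C=C gives a 1,5-keto-aldehyde whose methyl ketone (enolisable on one side only) closes onto the aldehyde in an intramolecular aldol condensation, a net one-carbon ring expansion that leaves the stereocentre (β to the aldehyde) untouched.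

**Step 3**
Reactants: 4 (5S)-5-(2,2-dimethoxyethyl)-6,6-dimethylcyclohex-2-en-1-one
Product: 5 (5S)-5-(2,2-dimethoxyethyl)-2-iodo-6,6-dimethylcyclohex-2-en-1-one
Conditions: I2, pyridine, CH2Cl2, rt
Reagents that add atoms: iodine II
Why: Johnson α-iodination of the enone (pyridine conjugate addition, iodination of the enolate, elimination) works because the β-carbon is unhindered and the α'-position is blocked.

**Step 4**
Reactants: 5 (5S)-5-(2,2-dimethoxyethyl)-2-iodo-6,6-dimethylcyclohex-2-en-1-one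
Product: 6 (5S)-5-(2,2-dimethoxyethyl)-2,6,6-trimethylcyclohex-2-en-1-one
Conditions: MeB(OH)2, PdCl2(dppf) (5 mol%), K3PO4, dioxane/H2O, 80 °C
Reagents that add atoms: methylboronic acid CB(O)O
Why: Suzuki–Miyaura coupling of the α-iodoenone installs the C5 methyl without touching the acetal or the stereocentre.

**Step 5**
Reactants: 6 (5S)-5-(2,2-dimethoxyethyl)-2,6,6-trimethylcyclohex-2-en-1-one
Product: 7 (1R,4S,6R)-4-(2,2-dimethoxyethyl)-1,3,3-trimethyl-7-oxabicyclo[4.1.0]heptan-2-one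
Conditions: 30% H2O2, NaOH (cat.), MeOH, 0 °C
Reagents that add atoms: hydrogen peroxide OO
Why: Weitz–Scheffer nucleophilic epoxidation, in which hydroperoxide adds axially to the β-carbon on the face away from the C2 arm (as with carvone), so both new epoxide centres are set trans to the bought centre.

**Step 6**
Reactants: 7 (1R,4S,6R)-4-(2,2-dimethoxyethyl)-1,3,3-trimethyl-7-oxabicyclo[4.1.0]heptan-2-one
Product: 8 (1R,5S)-5-(2,2-dimethoxyethyl)-2,4,4-trimethylcyclohex-2-en-1-ol
Conditions: N2H4·H2O, AcOH (cat.), MeOH, 0 °C → rt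
Reagents that add atoms: none
Why: Wharton transposition, in which the epoxy hydrazone fragments with loss of N2 to the transposed allylic alcohol; the C4–O bond is never broken, so the carbinol stays trans to the C2 arm.

**Step 7**
Reactants: 8 (1R,5S)-5-(2,2-dimethoxyethyl)-2,4,4-trimethylcyclohex-2-en-1-ol
Product: 11 [(1R,5S)-5-(2,2-dimethoxyethyl)-2,6,6-trimethylcyclohex-2-en-1-yl]methanol, via stannylmethyl ether 9 (not isolated), via lithiomethyl ether 10 (not isolated)
Conditions: KH, THF, 0 °C; Bu3SnCH2I, rt; then n-BuLi, −78 °C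
Reagents that add atoms: tributyl(iodomethyl)stannane CCCC[Sn](CCCC)(CCCC)CI
Why: Williamson etherification and tin–lithium exchange set up the [2,3]-sigmatropic Wittig–Still rearrangement, whose five-membered envelope transition state delivers the CH2O carbon to C6 on the face that carried the C4–O bond while the alkene moves to C4=C5, so C6 is set by 1,3-chirality transfer, trans to the C2 arm.

**Step 8**
Reactants: 11 [(1R,5S)-5-(2,2-dimethoxyethyl)-2,6,6-trimethylcyclohex-2-en-1-yl]methanol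
Product: 13 ethyl (2E)-4-[(1S,5R)-5-(hydroxymethyl)-4,6,6-trimethylcyclohex-3-en-1-yl]-2-methylbut-2-enoate, via ring hydroxy aldehyde 12 (not isolated)
Conditions: p-TsOH·H2O (0.1 equiv), THF/H2O, 40 °C; then Ph3P=C(Me)CO2Et (1.5 equiv), rt
Reagents that add atoms: ethyl 2-(triphenylphosphoranylidene)propanoate CCOC(=O)C(C)=P(c1ccccc1)(c1ccccc1)c1ccccc1
Why: Acetal hydrolysis frees the aldehyde, which is taken in the same pot by a water-tolerant stabilised ylide in a Wittig reaction that gives the (E)-trisubstituted enoate.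

**Step 9**
Reactants: 13 ethyl (2E)-4-[(1S,5R)-5-(hydroxymethyl)-4,6,6-trimethylcyclohex-3-en-1-yl]-2-methylbut-2-enoate
Product: 14 ethyl (2E)-2-methyl-4-[(1S,5R)-4,6,6-trimethyl-5-{[(1-phenyl-1H-tetrazol-5-yl)sulfanyl]methyl}cyclohex-3-en-1-yl]but-2-enoate
Conditions: 1-phenyl-1H-tetrazole-5-thiol, PPh3, DIAD, THF, 0 °C → rt
Reagents that add atoms: 1-phenyl-1H-tetrazole-5-thiol Sc1nnnn1-c1ccccc1
Why: Mitsunobu thioetherification of the primary alcohol with an acidic thiol proceeds at the CH2 carbon, so no stereocentre is involved.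

**Step 10**
Reactants: 14 ethyl (2E)-2-methyl-4-[(1S,5R)-4,6,6-trimethyl-5-{[(1-phenyl-1H-tetrazol-5-yl)sulfanyl]methyl}cyclohex-3-en-1-yl]but-2-enoate
Product: 15 ethyl (2E)-2-methyl-4-[(1S,5R)-4,6,6-trimethyl-5-{[(1-phenyl-1H-tetrazol-5-yl)sulfonyl]methyl}cyclohex-3-en-1-yl]but-2-enoate
Conditions: (NH4)6Mo7O24·4H2O (10 mol%), 30% H2O2, EtOH, 0 °C → rt
Reagents that add atoms: hydrogen peroxide OO
Why: Molybdate-catalysed peroxide oxidation takes the sulfide to the sulfone chemoselectively, sparing the trisubstituted ring alkene and the enoate.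

**Step 11**
Reactants: 16 diethyl (S)-malate, 17 prenyl bromide (1-bromo-3-methylbut-2-ene)
Product: 18 diethyl (2S,3R)-2-hydroxy-3-(3-methylbut-2-en-1-yl)butanedioate
Conditions: LiN(i-Pr)2 (2.2 equiv), THF, −78 → −20 °C; then 17, −78 → −10 °C
Reagents that add atoms: none
Why: Fráter–Seebach alkylation, in which the chelated alkoxide–enolate dianion is attacked anti to the alkoxide, so the bought carbinol sets the new C3 centre (anti, about 10:1).

**Step 12**
Reactants: 18 diethyl (2S,3R)-2-hydroxy-3-(3-methylbut-2-en-1-yl)butanedioate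
Product: 19 (3S,4R)-2,5-dimethyl-4-(3-methylbut-2-en-1-yl)hexane-2,3,5-triol
Conditions: MeMgBr (6 equiv), THF, 0 °C → rt
Reagents that add atoms: methylmagnesium bromide C[Mg]Br
Why: Double Grignard addition to both esters builds the C1' dimethylcarbinol and turns the malate carbinol into a cleavable glycol, and the minor diastereomer from step 11 is removed at this crystalline triol.

**Step 13**
Reactants: 19 (3S,4R)-2,5-dimethyl-4-(3-methylbut-2-en-1-yl)hexane-2,3,5-triol
Product: 21 (3E,5R)-5-(2-hydroxypropan-2-yl)-8-methylnona-3,7-dien-2-one, via β-hydroxy aldehyde 20 (not isolated)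
Conditions: NaIO4 on SiO2, Ph3P=CHC(O)Me, CH2Cl2, rt → 40 °C
Reagents that add atoms: 1-(triphenylphosphoranylidene)propan-2-one CC(=O)C=P(c1ccccc1)(c1ccccc1)c1ccccc1
Why: Periodate glycol cleavage excises the malate carbinol as acetone, and the sensitive α-chiral β-hydroxy aldehyde is trapped at once by a base-free Wittig reaction with a stabilised ylide, which gives the E-enone without retro-aldol or epimerisation.

**Step 14**
Reactants: 21 (3E,5R)-5-(2-hydroxypropan-2-yl)-8-methylnona-3,7-dien-2-one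
Product: 22 (4E,6R)-6-(2-hydroxypropan-2-yl)-3,9-dimethyldeca-1,4,8-trien-3-ol (both C3 epimers)
Conditions: CH2=CHMgBr (2.5 equiv), THF, −78 → 0 °C
Reagents that add atoms: vinylmagnesium bromide C=C[Mg]Br
Why: 1,2-Grignard addition to the enone, as in the vinyl-ionol synthesis, gives a carbinol whose configuration is irrelevant because it is ionised in the next step.

**Step 15**
Reactants: 22 (4E,6R)-6-(2-hydroxypropan-2-yl)-3,9-dimethyldeca-1,4,8-trien-3-ol
Product: 23 [(2E,4E,6R)-6-(2-hydroxypropan-2-yl)-3,9-dimethyldeca-2,4,8-trien-1-yl]triphenylphosphonium bromide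
Conditions: Ph3P·HBr, MeOH/CH2Cl2, 0 °C → rt
Reagents that add atoms: triphenylphosphine hydrobromide [Br-].[PH+](c1ccccc1)(c1ccccc1)c1ccccc1
Why: Only the doubly allylic tertiary carbinol ionises, and the phosphine captures the pentadienyl cation at its primary terminus (allylic transposition, as in the classical carotenoid phosphonium salts) to give the mainly E conjugated salt, leaving the non-allylic tertiary alcohol and C2' intact.

**Step 16**
Reactants: 23 [(2E,4E,6R)-6-(2-hydroxypropan-2-yl)-3,9-dimethyldeca-2,4,8-trien-1-yl]triphenylphosphonium bromide, 24 crocetindial, (2E,4E,6E,8E,10E,12E,14E)-2,6,11,15-tetramethylhexadeca-2,4,6,8,10,12,14-heptaenedial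
Product: 25 (2E,4E,6E,8E,10E,12E,14E,16E,18E,20E,22R)-22-(2-hydroxypropan-2-yl)-2,6,11,15,19,25-hexamethylhexacosa-2,4,6,8,10,12,14,16,18,20,24-undecaenal
Conditions: 24 (3 equiv), NaOMe, MeOH/CH2Cl2, 0 °C → rt; then I2 (cat.), CH2Cl2, daylight
Reagents that add atoms: none
Why: Wittig reaction of the semi-stabilised allylic ylide with an excess of the dialdehyde gives the mono-olefination product, and iodine-catalysed equilibration brings the new C7'=C8' bond to E.

**Step 17**
Reactants: 15 ethyl (2E)-2-methyl-4-[(1S,5R)-4,6,6-trimethyl-5-{[(1-phenyl-1H-tetrazol-5-yl)sulfonyl]methyl}cyclohex-3-en-1-yl]but-2-enoate, 25 (2E,4E,6E,8E,10E,12E,14E,16E,18E,20E,22R)-22-(2-hydroxypropan-2-yl)-2,6,11,15,19,25-hexamethylhexacosa-2,4,6,8,10,12,14,16,18,20,24-undecaenal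
Product: 26 ethyl (2E)-4-[(1S,5R)-5-[(1E,3E,5E,7E,9E,11E,13E,15E,17E,19E,21E,23R)-23-(2-hydroxypropan-2-yl)-3,7,12,16,20,26-hexamethylheptacosa-1,3,5,7,9,11,13,15,17,19,21,25-dodecaen-1-yl]-4,6,6-trimethylcyclohex-3-en-1-yl]-2-methylbut-2-enoate
Conditions: 15 (1.3 equiv), KN(SiMe3)2, DME, −60 °C; then 25, −60 °C → rt
Reagents that add atoms: none
Why: Julia–Kocienski olefination, in which the metallated tetrazolyl sulfone adds to the aldehyde and Smiles rearrangement with loss of SO2 gives the E C7=C8 bond; the deprotonated carbon is C7, so C6 is not epimerised.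

**Step 18**
Reactants: 26 ethyl ester of the target (C4'' of the ring side chain as CO2Et)
Product: 27 target, (2S,6R,2'R)-2-[(2E)-4-hydroxy-3-methylbut-2-enyl]-2'-(3-methylbut-2-enyl)-3',4'-didehydro-1',2'-dihydro-ε,ψ-caroten-1'-ol
Conditions: (i-Bu)2AlH (5 equiv), CH2Cl2/THF, −78 °C
Reagents that add atoms: none
Why: Hydride 1,2-reduction of the enoate gives the (E)-allylic alcohol without touching the polyene, the tertiary alcohol or any stereocentre.

**Compound list**
1 | (S)-α-campholenic aldehyde, 2-[(1S)-2,2,3-trimethylcyclopent-3-en-1-yl]acetaldehyde | O=CC[C@@H]1CC=C(C)C1(C)C | starting material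
2 | (4S)-4-(2,2-dimethoxyethyl)-1,5,5-trimethylcyclopent-1-ene | COC(OC)C[C@@H]1CC=C(C)C1(C)C | intermediate
3 | (3S)-3-(2,2-dimethoxyethyl)-4,4-dimethyl-5-oxohexanal | COC(OC)C[C@H](CC=O)C(C)(C)C(C)=O | intermediate
4 | (5S)-5-(2,2-dimethoxyethyl)-6,6-dimethylcyclohex-2-en-1-one | O=C1C=CC[C@@H](CC(OC)OC)C1(C)C | intermediate
5 | (5S)-5-(2,2-dimethoxyethyl)-2-iodo-6,6-dimethylcyclohex-2-en-1-one | O=C1C(I)=CC[C@@H](CC(OC)OC)C1(C)C | intermediate
6 | (5S)-5-(2,2-dimethoxyethyl)-2,6,6-trimethylcyclohex-2-en-1-one | O=C1C(C)=CC[C@@H](CC(OC)OC)C1(C)C | intermediate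
7 | (1R,4S,6R)-4-(2,2-dimethoxyethyl)-1,3,3-trimethyl-7-oxabicyclo[4.1.0]heptan-2-one | O=C1[C@]2(C)O[C@@H]2C[C@@H](CC(OC)OC)C1(C)C | intermediate
8 | (1R,5S)-5-(2,2-dimethoxyethyl)-2,4,4-trimethylcyclohex-2-en-1-ol | O[C@H]1C(C)=CC(C)(C)[C@H](CC(OC)OC)C1 | intermediate
9 | tributyl({[(1R,5S)-5-(2,2-dimethoxyethyl)-2,4,4-trimethylcyclohex-2-en-1-yl]oxy}methyl)stannane | CCCC[Sn](CCCC)(CCCC)CO[C@H]1C(C)=CC(C)(C)[C@H](CC(OC)OC)C1 | intermediate
10 | ({[(1R,5S)-5-(2,2-dimethoxyethyl)-2,4,4-trimethylcyclohex-2-en-1-yl]oxy}methyl)lithium | [Li]CO[C@H]1C(C)=CC(C)(C)[C@H](CC(OC)OC)C1 | intermediate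
11 | [(1R,5S)-5-(2,2-dimethoxyethyl)-2,6,6-trimethylcyclohex-2-en-1-yl]methanol | OC[C@@H]1C(C)=CC[C@@H](CC(OC)OC)C1(C)C | intermediate
12 | 2-[(1S,5R)-5-(hydroxymethyl)-4,6,6-trimethylcyclohex-3-en-1-yl]acetaldehyde | OC[C@@H]1C(C)=CC[C@@H](CC=O)C1(C)C | intermediate
13 | ethyl (2E)-4-[(1S,5R)-5-(hydroxymethyl)-4,6,6-trimethylcyclohex-3-en-1-yl]-2-methylbut-2-enoate | OC[C@@H]1C(C)=CC[C@@H](C/C=C(\C)C(=O)OCC)C1(C)C | intermediate
14 | ethyl (2E)-2-methyl-4-[(1S,5R)-4,6,6-trimethyl-5-{[(1-phenyl-1H-tetrazol-5-yl)sulfanyl]methyl}cyclohex-3-en-1-yl]but-2-enoate | c1ccccc1-n1nnnc1SC[C@@H]1C(C)=CC[C@@H](C/C=C(\C)C(=O)OCC)C1(C)C | intermediate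
15 | ethyl (2E)-2-methyl-4-[(1S,5R)-4,6,6-trimethyl-5-{[(1-phenyl-1H-tetrazol-5-yl)sulfonyl]methyl}cyclohex-3-en-1-yl]but-2-enoate | c1ccccc1-n1nnnc1S(=O)(=O)C[C@@H]1C(C)=CC[C@@H](C/C=C(\C)C(=O)OCC)C1(C)C | intermediate
16 | diethyl (S)-malate | CCOC(=O)C[C@H](O)C(=O)OCC | starting material
17 | prenyl bromide, 1-bromo-3-methylbut-2-ene | CC(C)=CCBr | starting material
18 | diethyl (2S,3R)-2-hydroxy-3-(3-methylbut-2-en-1-yl)butanedioate | CCOC(=O)[C@@H](O)[C@@H](CC=C(C)C)C(=O)OCC | intermediate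
19 | (3S,4R)-2,5-dimethyl-4-(3-methylbut-2-en-1-yl)hexane-2,3,5-triol | CC(C)(O)[C@@H](O)[C@@H](CC=C(C)C)C(C)(C)O | intermediate
20 | (2S)-3-hydroxy-3-methyl-2-(3-methylbut-2-en-1-yl)butanal | CC(C)=CC[C@H](C=O)C(C)(C)O | intermediate
21 | (3E,5R)-5-(2-hydroxypropan-2-yl)-8-methylnona-3,7-dien-2-one | CC(C)=CC[C@H](/C=C/C(C)=O)C(C)(C)O | intermediate
22 | (4E,6R)-6-(2-hydroxypropan-2-yl)-3,9-dimethyldeca-1,4,8-trien-3-ol (C3 epimers) | CC(C)=CC[C@H](/C=C/C(C)(O)C=C)C(C)(C)O | intermediate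
23 | [(2E,4E,6R)-6-(2-hydroxypropan-2-yl)-3,9-dimethyldeca-2,4,8-trien-1-yl]triphenylphosphonium bromide | CC(C)=CC[C@H](/C=C/C(C)=C/C[P+](c1ccccc1)(c1ccccc1)c1ccccc1)C(C)(C)O.[Br-] | intermediate
24 | crocetindial, (2E,4E,6E,8E,10E,12E,14E)-2,6,11,15-tetramethylhexadeca-2,4,6,8,10,12,14-heptaenedial | O=C/C(C)=C/C=C/C(C)=C/C=C/C=C(C)/C=C/C=C(C)/C=O | starting material
25 | (2E,4E,6E,8E,10E,12E,14E,16E,18E,20E,22R)-22-(2-hydroxypropan-2-yl)-2,6,11,15,19,25-hexamethylhexacosa-2,4,6,8,10,12,14,16,18,20,24-undecaenal | CC(C)=CC[C@H](/C=C/C(C)=C/C=C/C(C)=C/C=C/C(C)=C/C=C/C=C(C)/C=C/C=C(C)/C=O)C(C)(C)O | intermediate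
26 | ethyl ester of the target (ring side chain CH2–CH=C(CH3)–CO2Et, otherwise identical) | CC(C)=CC[C@H](/C=C/C(C)=C/C=C/C(C)=C/C=C/C(C)=C/C=C/C=C(C)/C=C/C=C(C)/C=C/[C@@H]1C(C)=CC[C@@H](C/C=C(\C)C(=O)OCC)C1(C)C)C(C)(C)O | intermediate
27 | CNP0409952.2, (2S,6R,2'R)-2-[(2E)-4-hydroxy-3-methylbut-2-enyl]-2'-(3-methylbut-2-enyl)-3',4'-didehydro-1',2'-dihydro-ε,ψ-caroten-1'-ol | CC(C)=CC[C@H](/C=C/C(C)=C/C=C/C(C)=C/C=C/C(C)=C/C=C/C=C(C)/C=C/C=C(C)/C=C/[C@@H]1C(C)=CC[C@@H](C/C=C(\C)CO)C1(C)C)C(C)(C)O | target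

**Step count and risks**
Total step count: 18. Longest linear sequence: 12 steps (steps 1 to 10, then 17 and 18); the acyclic branch is 6 steps (11 to 16) before the junction.

Most likely to fail, first: step 7. The lithiomethyl ether may prefer the [1,2]-shift, or may not reach the crowded C6 next to the quaternary carbon. The fallback sets out from 8 and comes back to the route at 11. DCC/DMAP esterification of 8 with (4-methylphenyl)sulfonylacetic acid gives the allylic tosylacetate F1. Its decarboxylative Claisen rearrangement (BSA, KOAc cat., toluene, 110 °C) is a thermal [3,3] shift that tolerates a hindered terminus and puts the carbon on the same face, giving the homoallylic tolyl sulfone F2. Lithiation (n-BuLi, THF, −78 °C) and oxidation with bis(trimethylsilyl) peroxide expel sulfinate and give the ring aldehyde F3, which is reduced at once with NaBH4 in MeOH to 11.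

Second: step 6. The ketone of 7 is flanked by two fully substituted carbons, so hydrazone formation may be too slow and the epoxide may open first. The fallback sets out from 7 and comes back at 8. NaBH4/CeCl3·7H2O in MeOH gives the epoxy alcohol F4 (either carbinol epimer serves). NaH, CS2, then MeI give the epoxy xanthate F5. Bu3SnH with AIBN in benzene at 80 °C generates the C6 radical, which opens the epoxide, and the alkoxyl radical takes hydrogen from the stannane; this gives 8 with the C4–O bond and its configuration unchanged.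

Third: step 17. The β-branched sulfone anion may add poorly to the polyenal or give an E/Z mixture. The fallback sets out from 13 and comes back at 26. I2, PPh3 and imidazole in CH2Cl2 give the primary iodide F6. PPh3 in MeCN at 85 °C gives the phosphonium iodide F7. Ylide formation with NaN(SiMe3)2 in THF at −78 °C, addition of 25 and iodine-catalysed Z to E equilibration of the new C7=C8 bond give 26.

**Further compounds**
F1 | step 7 | (1R,5S)-5-(2,2-dimethoxyethyl)-2,4,4-trimethylcyclohex-2-en-1-yl 2-[(4-methylphenyl)sulfonyl]acetate | Cc1ccc(cc1)S(=O)(=O)CC(=O)O[C@H]1C(C)=CC(C)(C)[C@H](CC(OC)OC)C1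
F2 | step 7 | 1-({[(1R,5S)-5-(2,2-dimethoxyethyl)-2,6,6-trimethylcyclohex-2-en-1-yl]methyl}sulfonyl)-4-methylbenzene | Cc1ccc(cc1)S(=O)(=O)C[C@@H]1C(C)=CC[C@@H](CC(OC)OC)C1(C)C
F3 | step 7 | (1R,5S)-5-(2,2-dimethoxyethyl)-2,6,6-trimethylcyclohex-2-ene-1-carbaldehyde | O=C[C@@H]1C(C)=CC[C@@H](CC(OC)OC)C1(C)C
F4 | step 6 | 4-(2,2-dimethoxyethyl)-1,3,3-trimethyl-7-oxabicyclo[4.1.0]heptan-2-ol (epoxide and C4 configured as in 7, carbinol epimers) | OC1[C@]2(C)O[C@@H]2C[C@@H](CC(OC)OC)C1(C)C
F5 | step 6 | O-[4-(2,2-dimethoxyethyl)-1,3,3-trimethyl-7-oxabicyclo[4.1.0]heptan-2-yl] S-methyl carbonodithioate (configured as F4) | CSC(=S)OC1[C@]2(C)O[C@@H]2C[C@@H](CC(OC)OC)C1(C)C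
F6 | step 17 | ethyl (2E)-4-[(1S,5R)-5-(iodomethyl)-4,6,6-trimethylcyclohex-3-en-1-yl]-2-methylbut-2-enoate | IC[C@@H]1C(C)=CC[C@@H](C/C=C(\C)C(=O)OCC)C1(C)C
F7 | step 17 | {[(1R,5S)-5-[(2E)-4-ethoxy-3-methyl-4-oxobut-2-en-1-yl]-2,6,6-trimethylcyclohex-2-en-1-yl]methyl}triphenylphosphonium iodide | [I-].c1ccccc1[P+](c1ccccc1)(c1ccccc1)C[C@@H]1C(C)=CC[C@@H](C/C=C(\C)C(=O)OCC)C1(C)C
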